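I decide to count turnovers first, to learn whether these flasks are still changing at their end. In each flask D, E and G compete for J, and D.J is the product asked for. D can also pair with itself to X, and D.J can go on to Q.

| setting | spring | east | north | west | north-west |
|---|---|---|---|---|---|
| D | 0.025 M | 0.050 M | 0.050 M | 0.050 M | 0.050 M |
| J | 0.045 M | 0.0450 M | 0.0450 M | 0.0450 M | 0.0450 M |
| E | 0.050 M | 0.0500 M | 0.0500 M | 0.0500 M | 0.0500 M |
| G | 0.10 M | 0.100 M | 0.100 M | 0.100 M | 0.100 M |
| temperature | 125 °C |  | 125 °C | 110 °C | 140 °C |
| remark | run made earlier | at 110 °C until 25 min, from then on at 140 °C |  |  |  |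
| time |  | 80 min | 80 min | 80 min | 80 min |

spring run (percent of the D charged): time / min: D.J / % = 0.667: 0; 1.00: 5; 2.00: 9; 3.00: 9; 5.00: 14; 8.00: 16

(scatter of a reading: 1.5 percentage points)

1. the best flask by amount of D.J, in percent of the D charged; "all alike" if 1.5 percentage points covers them all (east / north / west / north-west / all alike)
2. amount of D.J at the end, in percent of the D charged, east
3. amount of D.J at the end, in percent of the D charged, north
4. amount of D.J at the end, in percent of the D charged, west
5. amount of D.J at the end, in percent of the D charged, north-west

- percent here means D units held: one X counts as two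
- candidate steps: D + J -> D.J; E + J -> E.J; G + J -> G.J; D.J -> Q; J <-> Z; 2 D -> X
- the earlier runs do not show what temperature does; that part of a forecast is a guess

Is the reaction over by the end? The spring readings climb to 16% at 8.00 min. The first reading past half of that is 9%, at 2.00 min, and I call this time th. The run time holds 40.0 such times, and this count is n, the number of turnovers: run time divided by th. Temperature is a guess, but even a factor of 10 on th for the cold of west leaves n at 4.00. So I read each end value as the plateau, minus any later loss.

How high is that plateau with twice the D? J is the limiting reagent, since E and G together hold 0.150 M against 0.0450 M of J. By the last spring reading, which carries the scatter, D.J had taken 8.89% of the J, and I take that as the spring plateau. Doubling D should about double that share, to 17.8%, and the percentage of the larger charge comes back to 16.0%.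

Does anything eat this plateau? The spring readings show no fall by 8.00 min, so they give me no rate for the loss to Q. I commit to the plateau figure for east, north, west and north-west, a little lower if X takes much D, and assuming heat favours none of the competitors.

The forecast names west as best, with 16% there, 14% in north, 12% in east and 9% in north-west: “Heat should speed the loss, so the coolest flask probably retains most”.

The flasks give 15.8% in east, 16.4% in north, 16.0% in west and 16.4% in north-west, so the answer is all alike.

    D + J → D.J (k = 0.465 L mol⁻¹ min⁻¹, Ea = 86.0 kJ mol⁻¹)
    E + J → E.J (k = 0.283 L mol⁻¹ min⁻¹, Ea = 68.0 kJ mol⁻¹)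
    G + J → G.J (k = 0.756 L mol⁻¹ min⁻¹, Ea = 86.0 kJ mol⁻¹)
    D.J → Q (k = 1.95 × 10⁻⁵ min⁻¹, Ea = 130 kJ mol⁻¹)
    J ⇌ Z (K = 1.10, k = 0.00208 min⁻¹, Ea = 110 kJ mol⁻¹, ΔH = 0 kJ mol⁻¹)
    2 D → X (k = 0.270 L mol⁻¹ min⁻¹, Ea = 80.0 kJ mol⁻¹)
    (constants at 110 °C)

North-west did half of its D + J turnover in 0.860 min, so its n is 93.1. Heat leaves north-west's D.J where west's stands partly because D + J and G + J both have 86.0 kJ mol⁻¹ and speed up together. North-west minus west is 0.43 percentage points, but it becomes 17 points without heat's effect on G + J, and −13 points without its effect on D + J. The largest single effect on north-west's D.J comes from G + J, since without that step the flask holds 42.4% rather than 16.4%. The neighbour flask, north-west stopped at 20 min, has n of 23.3 and already holds 16.7% of D.J.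

The earlier runs and the new flask are calculated for substances that don't exist, noise included.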